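Keep the teal flask closed and stirring until 1.5 h, and add nothing to it.

| setting | teal | amber | flask |
|---|---|---|---|
| electrophile | 0.059 M | 0.040 M | 0.059 M |
| buffer base | 0.20 equiv | 0.20 equiv | 0.200 equiv |
| buffer acid | 0.10 equiv | 0.10 equiv | 0.100 equiv |
| solid nucleophile | 2.5 equiv | 2.5 equiv | 2.50 equiv |
| remark | the very flask that is asked about, followed so far | run made earlier |  |
| time |  |  | 1.5 h |

| run | time / min | electrophile / % | target / % |
|---|---|---|---|
| teal | 2.50 | 100.8 | 0 |
| teal | 5.00 | 100.3 | 0.9 |
| teal | 8.00 | 100.1 | 0.2 |
| teal | 10.0 | 98.6 | 1.0 |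
| teal | 12.0 | 99.6 | 0.8 |
| teal | 15.0 | 98.6 | 2.4 |
| teal | 20.0 | 98.3 | 2.9 |
| amber | 10.0 | 99.8 | 1.4 |
| amber | 20.0 | 97.2 | 2.7 |
| amber | 25.0 | 96.4 | 6.6 |
| amber | 40.0 | 90.4 | 9.1 |
| amber | 50.0 | 86.4 | 11.8 |
| amber | 60.0 | 82.3 | 16.3 |

(scatter of a reading: 1 percentage point)

- at the start none of the solid nucleophile is in solution
- a reading or a percentage of target counts all its forms, free or not
- the earlier runs do not show the pH; that part of a forecast is a guess

* part of the electrophile that has reacted at 1.5 h
* pH of the solution at 1.5 h

At 20.0 min the teal flask still holds 98.3% of its electrophile, and its target, 2.9%, is level with the amber run's 2.7%, so this note borrows the amber curve for teal. The last stretch of that curve, carried straight on to the asked time, gives 27.1%. This note assumes one acid per electrophile reacted. The base reach 20.0% is then the part of the electrophile whose acid the buffer base can take up: the buffer capacity, in percent of electrophile. The straight line ends above the reach, pH should fall past that point, and this note supposes that the rate falls with it, so it expects the teal flask between 20.0% and 27.1%. The forecast says 32%, more than that straight line, at pH 6.5, and of released acid it says “lowering pH and possibly slowing the reaction”.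

The teal flask gives 24.3% at pH 6.44, with buffer base at 1.32% of its own charge. That conversion stands 4.3 percentage points past the reach, which on 0.059 M of electrophile is 0.00254 M of acid; adding the 1.55 × 10⁻⁴ M of buffer base still left gives 0.00270 M, and [protonated nucleophile] reads 0.00270 M.

    protonated nucleophile ⇌ nucleophile + acid, settled at all times (K = 1.30 × 10⁻⁶ M)
    buffer acid ⇌ buffer base + acid, settled at all times (K = 3.20 × 10⁻⁹ M)
    crystals ⇌ target, rate k3*(cs3 - [target]) while solid is left; crystals form when [target] > cs3 (solubility = 40.0 mM, k = 0.00133 s⁻¹)
    electrophile + nucleophile → acid + target + leaving group (k = 0.00591 M⁻¹ s⁻¹)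
    solid nucleophile ⇌ nucleophile, rate k5*(cs5 - [nucleophile]) while solid is left; crystals form when [nucleophile] > cs5 (solubility = 16.0 mM, k = 6.81 × 10⁻⁴ s⁻¹)

The same flask read at 25 min has 4.50% reacted, less than the reach, so the reach puts buffer base at 77.5% of its charge; the computed value is 77.6%.

The readings are calculated for an exercise.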